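The route rests on opening the 2H-pyran ring between O1 and C2 in the retro-electrocyclic sense: a 2,2-dimethyl-2H-chromene is the valence tautomer of an ortho-quinone methide whose 1-oxatriene (O1=C8a–C4a=C4–C3=C2) carries the gem-dimethyl terminus. In step 1 this open dienone is generated from 4-bromo-3-methoxyphenol and prenal and closes at once, so one operation forms C4–C4a and O1–C2 and delivers the complete pyran ring. The step exploits the phenolic ring carbon C4a, ortho to oxygen and para to the C7 methoxy group. The C6 bromine then carries an enone, an asymmetric conjugate alkynylation, an enantioselective methyl addition and a final Sonogashira heteroannulation to the benzofuran.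

Key step: step 1

Assumption: the sense of induction of each chiral catalyst or ligand is assigned by analogy with simpler substrates, except in the methyl addition of step 4, where it is to be established on the first run; elsewhere the antipode named is the one expected to give the configuration drawn.

Step 1
Reactants: 1 4-bromo-3-methoxyphenol; 2 3-methylbut-2-enal (prenal)
Product: 5 6-bromo-7-methoxy-2,2-dimethyl-2H-chromene, via benzodioxaborin 3 (not isolated), via ortho-quinone methide 4 (not isolated)
Conditions: PhB(OH)2 (1.1 equiv), EtCO2H (cat.), toluene, reflux, Dean–Stark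
Reagents that add atoms: none
Why: Phenylboronic acid condenses with phenol 1 and prenal 2 so that the aldehyde is delivered within a boron ester to the ring carbon ortho to the phenolic oxygen (boron-templated ortho-hydroxyalkylation), giving benzodioxaborin 3, which on heating loses its PhB=O unit by cycloreversion to the ortho-quinone methide 4. Thermal disrotatory oxa-6π electrocyclization of the 1-oxatriene in 4 then forms the O1–C2 bond, closes the pyran ring and restores the benzene ring, which drives the sequence. The closest known reaction type is the phenylboronic acid-mediated formal (3+3) chromenylation of phenols with α,β-unsaturated aldehydes. The six-membered ring closes in a pericyclic 6π mode and no stereocenter is formed; the reversible steps before it should let both geometrical isomers of 4 funnel through the one that can close. The selectivity required is regiochemical: of the two carbons ortho to the hydroxyl of 1, the one para to the methoxy group is activated and unhindered, the other is flanked by OH and OMe, and the para position is blocked by bromine.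

Step 2
Reactants: 5 6-bromo-7-methoxy-2,2-dimethyl-2H-chromene; 6 (E)-N-methoxy-N-methylbut-2-enamide
Product: 9 (E)-1-(7-methoxy-2,2-dimethyl-2H-chromen-6-yl)but-2-en-1-one, via aryllithium 7 (not isolated), via tetrahedral lithium adduct 8 (not isolated)
Conditions: n-BuLi, THF, −78 °C; then 6, −78 to −20 °C; AcOH, −78 °C
Reagents that add atoms: none
Why: Bromine–lithium exchange gives aryllithium 7, whose 1,2-addition to amide 6 stops at the chelated adduct 8 (Weinreb ketone synthesis), so over-addition is avoided and the E-enone is released only on the cold acidic quench.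

Step 3
Reactants: 9 (E)-1-(7-methoxy-2,2-dimethyl-2H-chromen-6-yl)but-2-en-1-one; 10 ethynyltriisopropylsilane
Product: 11 (S)-1-(7-methoxy-2,2-dimethyl-2H-chromen-6-yl)-3-methyl-5-(triisopropylsilyl)pent-4-yn-1-one
Conditions: [Rh(OAc)(C2H4)2]2 (2.5 mol%), (R)-DTBM-SEGPHOS (6 mol%), 1,4-dioxane, 80 °C
Reagents that add atoms: none
Why: Rhodium-catalysed asymmetric conjugate alkynylation of an enone, in which an alkynylrhodium species adds to the β-carbon of 9 from the face selected by the bulky chiral bisphosphine to set the (S)-methyl-bearing stereocenter, while the bulky silyl group suppresses alkyne dimerisation.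

Step 4
Reactants: 11 (S)-1-(7-methoxy-2,2-dimethyl-2H-chromen-6-yl)-3-methyl-5-(triisopropylsilyl)pent-4-yn-1-one
Product: 12 (2S,4S)-2-(7-methoxy-2,2-dimethyl-2H-chromen-6-yl)-4-methyl-6-(triisopropylsilyl)hex-5-yn-2-ol
Conditions: ZnMe2 (3 equiv), Ti(OiPr)4 (1.2 equiv), trans-1,2-bis(hydroxycamphorsulfonamido)cyclohexane (10 mol%, its enantiomer chosen for the (S)-carbinol), toluene, rt; then H2O
Reagents that add atoms: dimethylzinc, C[Zn]C
Why: Titanium-promoted catalytic enantioselective addition of a dialkylzinc to an aryl alkyl ketone, in which the chiral bis(sulfonamide) diol titanium complex delivers methyl to one ketone face to set the (S)-carbinol under catalyst control (the remote methyl stereocenter should exert little bias) and the silylated alkyne stays inert.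

Step 5
Reactants: 12 (2S,4S)-2-(7-methoxy-2,2-dimethyl-2H-chromen-6-yl)-4-methyl-6-(triisopropylsilyl)hex-5-yn-2-ol
Product: 13 (2S,4S)-2-(7-methoxy-2,2-dimethyl-2H-chromen-6-yl)-4-methylhex-5-yn-2-ol
Conditions: TBAF, THF, 0 °C to rt
Reagents that add atoms: none
Why: Fluoride-induced protodesilylation of the alkynylsilane under basic conditions that leave the acid-sensitive tertiary benzylic alcohol, the chromene and both stereocenters untouched.

Step 6
Reactants: 14 1-(2,4-dihydroxyphenyl)ethan-1-one
Product: 15 1-(2,4-dihydroxy-5-iodophenyl)ethan-1-one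
Conditions: NIS (1.0 equiv), MeCN, 0 °C to rt
Reagents that add atoms: N-iodosuccinimide, O=C1CCC(=O)N1I
Why: Electrophilic aromatic iodination at C5, the unhindered position ortho to the free 4-hydroxyl and para to the chelated 2-hydroxyl, in preference to the doubly flanked C3.

Step 7
Reactants: 13 (2S,4S)-2-(7-methoxy-2,2-dimethyl-2H-chromen-6-yl)-4-methylhex-5-yn-2-ol; 15 1-(2,4-dihydroxy-5-iodophenyl)ethan-1-one
Product: 17 1-[6-hydroxy-2-[(2S,4S)-4-hydroxy-4-(7-methoxy-2,2-dimethyl-2H-chromen-6-yl)pentan-2-yl]-1-benzofuran-5-yl]ethan-1-one, via ortho-alkynylphenol 16 (not isolated)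
Conditions: PdCl2(PPh3)2 (3 mol%), CuI (6 mol%), Et3N, DMF (degassed), 60 °C
Reagents that add atoms: none
Why: Sonogashira coupling gives ortho-alkynylphenol 16, whose non-chelated hydroxyl (para to the acetyl group) adds 5-endo-dig to the metal-activated alkyne to close the benzofuran (tandem Sonogashira–heteroannulation) under basic conditions that spare the tertiary alcohol and both stereocenters.

Compound list
1 | 4-bromo-3-methoxyphenol | COc1cc(O)ccc1Br | starting material
2 | 3-methylbut-2-enal (prenal) | CC(C)=CC=O | starting material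
3 | 6-bromo-7-methoxy-4-(2-methylprop-1-en-1-yl)-2-phenyl-4H-1,3,2-benzodioxaborine (racemic at C4) | COc1cc2OB(c3ccccc3)OC(C=C(C)C)c2cc1Br | intermediate
4 | (6Z)-4-bromo-3-methoxy-6-(3-methylbut-2-en-1-ylidene)cyclohexa-2,4-dien-1-one | O=C1C=C(OC)C(Br)=C/C1=C/C=C(C)C | intermediate
5 | 6-bromo-7-methoxy-2,2-dimethyl-2H-chromene | COc1cc2c(cc1Br)C=CC(C)(C)O2 | intermediate
6 | (E)-N-methoxy-N-methylbut-2-enamide | C/C=C/C(=O)N(C)OC | starting material
7 | (7-methoxy-2,2-dimethyl-2H-chromen-6-yl)lithium | COc1cc2c(cc1[Li])C=CC(C)(C)O2 | intermediate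
8 | lithium (E)-1-(7-methoxy-2,2-dimethyl-2H-chromen-6-yl)-1-[methoxy(methyl)amino]but-2-en-1-olate | COc1cc2c(cc1C(O[Li])(/C=C/C)N(C)OC)C=CC(C)(C)O2 | intermediate
9 | (E)-1-(7-methoxy-2,2-dimethyl-2H-chromen-6-yl)but-2-en-1-one | COc1cc2c(cc1C(=O)/C=C/C)C=CC(C)(C)O2 | intermediate
10 | ethynyltriisopropylsilane | C#C[Si](C(C)C)(C(C)C)C(C)C | starting material
11 | (S)-1-(7-methoxy-2,2-dimethyl-2H-chromen-6-yl)-3-methyl-5-(triisopropylsilyl)pent-4-yn-1-one | COc1cc2c(cc1C(=O)C[C@H](C)C#C[Si](C(C)C)(C(C)C)C(C)C)C=CC(C)(C)O2 | intermediate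
12 | (2S,4S)-2-(7-methoxy-2,2-dimethyl-2H-chromen-6-yl)-4-methyl-6-(triisopropylsilyl)hex-5-yn-2-ol | COc1cc2c(cc1[C@@](C)(O)C[C@H](C)C#C[Si](C(C)C)(C(C)C)C(C)C)C=CC(C)(C)O2 | intermediate
13 | (2S,4S)-2-(7-methoxy-2,2-dimethyl-2H-chromen-6-yl)-4-methylhex-5-yn-2-ol | COc1cc2c(cc1[C@@](C)(O)C[C@H](C)C#C)C=CC(C)(C)O2 | intermediate
14 | 1-(2,4-dihydroxyphenyl)ethan-1-one | CC(=O)c1ccc(O)cc1O | starting material
15 | 1-(2,4-dihydroxy-5-iodophenyl)ethan-1-one | CC(=O)c1cc(I)c(O)cc1O | intermediate
16 | 1-[2,4-dihydroxy-5-[(3S,5S)-5-hydroxy-5-(7-methoxy-2,2-dimethyl-2H-chromen-6-yl)-3-methylhex-1-yn-1-yl]phenyl]ethan-1-one | COc1cc2c(cc1[C@@](C)(O)C[C@H](C)C#Cc1cc(C(C)=O)c(O)cc1O)C=CC(C)(C)O2 | intermediate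
17 | 1-[6-hydroxy-2-[(2S,4S)-4-hydroxy-4-(7-methoxy-2,2-dimethyl-2H-chromen-6-yl)pentan-2-yl]-1-benzofuran-5-yl]ethan-1-one | COc1cc2c(cc1[C@@](C)(O)C[C@H](C)c1cc3cc(C(C)=O)c(O)cc3o1)C=CC(C)(C)O2 | target

Total step count: 7. Longest linear sequence: 6 steps (steps 1 to 5, then step 7); step 6 prepares the coupling partner.

Steps most likely to fail

Step 4. Methyl transfer from zinc to a hindered, electron-rich ortho-methoxyaryl ketone may be slow, and catalyst control of the ketone face may be incomplete. The fallback is a stereospecific lithiation–borylation that sets out from ketone 11 and comes back at alcohol 12. Corey–Bakshi–Shibata reduction of 11 with (R)-2-methyl-CBS-oxazaborolidine and BH3·SMe2 should give (1S,3S)-1-(7-methoxy-2,2-dimethyl-2H-chromen-6-yl)-3-methyl-5-(triisopropylsilyl)pent-4-yn-1-ol F1. Carbamoylation (i-Pr2NCOCl, Et3N, CH2Cl2, reflux) gives the N,N-diisopropylcarbamate F2. Deprotonation of F2 with s-BuLi (Et2O, −78 °C) proceeds with retention, trapping with 2-methyl-4,4,5,5-tetramethyl-1,3,2-dioxaborolane places boron where hydrogen was, and the 1,2-metallate rearrangement (MgBr2, MeOH, warming) moves methyl to carbon with inversion, giving the tertiary pinacol boronic ester F3. Oxidation of F3 (NaOH, H2O2) with retention gives 12.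

Step 3. Enantiofacial discrimination on the ortho-substituted aryl enone may be insufficient, and alkyne oligomerisation may compete. The fallback takes the stereocenter from a reduced ynone and makes the carbon–carbon bond by SN2 displacement; it sets out from bromide 5 (as aryllithium 7) and comes back at ketone 11. Noyori asymmetric transfer hydrogenation of commercial 4-(triisopropylsilyl)but-3-yn-2-one (RuCl(p-cymene)[(S,S)-TsDPEN], i-PrOH) should give (S)-4-(triisopropylsilyl)but-3-yn-2-ol F4. Mesylation (MsCl, Et3N, CH2Cl2, 0 °C) gives the methanesulfonate F5. Displacement with sodium dimethyl malonate (NaH, DMF) with inversion gives the malonate F6; the descriptor stays S because the priorities change, and the bulky silyl group blocks attack at the alkyne terminus. Krapcho demethoxycarbonylation (LiCl, wet DMSO, 140 °C) gives methyl (S)-3-methyl-5-(triisopropylsilyl)pent-4-ynoate F7. Treatment with MeNHOMe·HCl and i-PrMgCl (THF, −20 °C) gives the Weinreb amide F8, and acylation of 7 with F8 as in step 2 delivers 11.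

Step 7. With two free phenols present, the sequence may stall after the coupling, or copper-mediated oxidative homocoupling may consume alkyne 13. The fallback is a protected, stepwise variant that sets out from 15 and 13 and comes back at 16 and then 17. Acetylation of 15 (Ac2O, pyridine, DMAP) gives 4-acetyl-6-iodo-1,3-phenylene diacetate F9. Sonogashira coupling of F9 with 13 at room temperature (PdCl2(PPh3)2, CuI, Et3N, THF) gives the aryl alkyne diacetate F10. Methanolysis (K2CO3, MeOH, 50 °C) releases 16, which should cyclise 5-endo-dig under the same basic conditions to 17.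

Further compounds
F1 | step 4 | (1S,3S)-1-(7-methoxy-2,2-dimethyl-2H-chromen-6-yl)-3-methyl-5-(triisopropylsilyl)pent-4-yn-1-ol | COc1cc2c(cc1[C@@H](O)C[C@H](C)C#C[Si](C(C)C)(C(C)C)C(C)C)C=CC(C)(C)O2
F2 | step 4 | (1S,3S)-1-(7-methoxy-2,2-dimethyl-2H-chromen-6-yl)-3-methyl-5-(triisopropylsilyl)pent-4-yn-1-yl N,N-diisopropylcarbamate | COc1cc2c(cc1[C@@H](OC(=O)N(C(C)C)C(C)C)C[C@H](C)C#C[Si](C(C)C)(C(C)C)C(C)C)C=CC(C)(C)O2
F3 | step 4 | 2-[(2R,4S)-2-(7-methoxy-2,2-dimethyl-2H-chromen-6-yl)-4-methyl-6-(triisopropylsilyl)hex-5-yn-2-yl]-4,4,5,5-tetramethyl-1,3,2-dioxaborolane | COc1cc2c(cc1[C@@](C)(B3OC(C)(C)C(C)(C)O3)C[C@H](C)C#C[Si](C(C)C)(C(C)C)C(C)C)C=CC(C)(C)O2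
F4 | step 3 | (S)-4-(triisopropylsilyl)but-3-yn-2-ol | C[C@H](O)C#C[Si](C(C)C)(C(C)C)C(C)C
F5 | step 3 | (S)-4-(triisopropylsilyl)but-3-yn-2-yl methanesulfonate | C[C@H](OS(C)(=O)=O)C#C[Si](C(C)C)(C(C)C)C(C)C
F6 | step 3 | dimethyl 2-[(S)-4-(triisopropylsilyl)but-3-yn-2-yl]propanedioate | COC(=O)C(C(=O)OC)[C@H](C)C#C[Si](C(C)C)(C(C)C)C(C)C
F7 | step 3 | methyl (S)-3-methyl-5-(triisopropylsilyl)pent-4-ynoate | COC(=O)C[C@H](C)C#C[Si](C(C)C)(C(C)C)C(C)C
F8 | step 3 | (S)-N-methoxy-N,3-dimethyl-5-(triisopropylsilyl)pent-4-ynamide | CON(C)C(=O)C[C@H](C)C#C[Si](C(C)C)(C(C)C)C(C)C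
F9 | step 7 | 4-acetyl-6-iodo-1,3-phenylene diacetate | CC(=O)c1cc(I)c(OC(C)=O)cc1OC(C)=O
F10 | step 7 | 4-acetyl-6-[(3S,5S)-5-hydroxy-5-(7-methoxy-2,2-dimethyl-2H-chromen-6-yl)-3-methylhex-1-yn-1-yl]-1,3-phenylene diacetate | COc1cc2c(cc1[C@@](C)(O)C[C@H](C)C#Cc1cc(C(C)=O)c(OC(C)=O)cc1OC(C)=O)C=CC(C)(C)O2
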